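**Plan**
- Numbering (germacrane): ring C1–C10 with C10(CH3)=C1 and C4(C15H2OH)=C5; lactone O on C6, then C7–C11(CH3)–C12(=O); acyloxy group on C8.
- Retrosynthetic cuts, in order: the two silyl ethers; C1=C10 (ring-closing metathesis, so the ten-membered ring comes last); the C8 ester; C8–C9 (methallylation of a C8 aldehyde). C8 and C15 are then rejoined as the cis-diol of a temporary cyclohexene (ring atoms C4, C5, C6, C7, C8, C15). Then the pair O–C6 / C7–C11 is cut in one oxidative radical annulation with methylmalonic acid, and last C3–C4 (Negishi coupling), which leads back to the cis-dihydrodiol of bromobenzene.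
- Forward ring order: dioxolane-protected cyclohexadiene, then the γ-lactone (key step), then opening of the carbocycle by glycol cleavage to the C8 and C15 aldehydes, then the ten-membered ring.
- Enabling feature: the conjugated diene C4=C5–C6=C7 is locked s-cis in the six-membered ring. A radical entering at C7 leaves the allyl unit C6–C5–C4, whose near end C6 is captured by the carboxylate, and the dioxolane ring on C8/C15 shields one face.
- Stereochemistry: C6 and C7 come from the enantiopure diol (anti attack, forced cis fusion); C11 from ketonisation of the decarboxylation enol on the convex face; C8 from catalyst-controlled allylboration. The C4=C5 geometry is that of the ring olefin, C1=C10 (ring-cis) comes from metathesis, and the side-chain E olefin from a stabilised Wittig ylide.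

Key step: step 3

Assumption: diol 1, the toluene dioxygenase metabolite of bromobenzene, is taken as a purchasable enantiopure starting material; it is the source of the absolute configuration of the ring system.

**Step 1**
Reactants: 1 (1S,2S)-3-bromocyclohexa-3,5-diene-1,2-diol
Product: 2 (3aS,7aS)-4-bromo-2,2-dimethyl-3a,7a-dihydro-1,3-benzodioxole
Conditions: 2,2-dimethoxypropane, p-toluenesulfonic acid monohydrate (cat.), acetone, 0 to 25 °C
Reagents that add atoms: 2,2-dimethoxypropane, COC(C)(C)OC
Why: Acid-catalysed transketalisation of the cis-diol gives the cis-fused dioxolane, which stops aromatisation of the diene diol and later blocks one face of the diene.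

**Step 2**
Reactants: 2 (3aS,7aS)-4-bromo-2,2-dimethyl-3a,7a-dihydro-1,3-benzodioxole; 3 but-3-en-1-ylzinc bromide
Product: 4 (3aR,7aS)-4-(but-3-en-1-yl)-2,2-dimethyl-3a,7a-dihydro-1,3-benzodioxole
Conditions: PdCl2(dppf) (3 mol %), THF, 0 to 25 °C
Reagents that add atoms: but-3-en-1-ylzinc bromide (3), C=CCC[Zn]Br
Why: Negishi sp2–sp3 coupling (oxidative addition of zerovalent palladium into the vinyl C–Br bond, transmetalation from zinc, reductive elimination), with the wide bite angle of dppf suppressing β-hydride elimination; no stereocentre is touched and C3–C4 is formed.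

**Step 3**
Reactants: 4 (3aR,7aS)-4-(but-3-en-1-yl)-2,2-dimethyl-3a,7a-dihydro-1,3-benzodioxole; 5 methylmalonic acid
Product: 6 tricyclic lactone acid (the cyclohexene of 4 with C4=C5 retained, carrying on C6/C7, on the face opposite the dioxolane, a cis-fused γ-lactone whose C11 bears CH3 and CO2H; drawn with CO2H on the convex face, the C11 epimer converges in step 4)
Conditions: Mn(OAc)3·2H2O (2.2 equiv), methylmalonic acid (1.5 equiv), KOAc (2 equiv), AcOH, 25 °C, argon
Reagents that add atoms: methylmalonic acid (5), CC(C(=O)O)C(=O)O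
Why: Mn(OAc)3 forms the trivalent manganese enolate of methylmalonic acid and releases by inner-sphere electron transfer the electrophilic radical at C11, which adds to C7, the unsubstituted terminus of the s-cis ring diene C7=C6–C5=C4, leaving an allyl radical over C6–C5–C4 that a second equivalent of Mn(OAc)3 oxidises to the allyl cation, and one carboxyl oxygen then bonds to C6, so that C7–C11 and O–C6 arise in one operation. The closest known reaction type is the Mn(OAc)3-mediated oxidative radical lactone annulation (carbolactonisation) of alkenes and conjugated dienes with malonic or cyanoacetic acids near room temperature. The γ-lactone closes in the 5-exo mode at the near end of the allyl cation, which is faster than seven-membered closure at C4 and leaves the C4=C5 olefin inside the six-membered ring. C7 is controlled by the cis-fused dioxolane on C8/C15, which forces the radical onto the opposite diene face, C6 by the ring fusion, since a five-membered lactone can only be cis-fused to the cyclohexene, and the quaternary C11 needs no control because step 4 flattens it. The step needs regioselectivity for C7 over C4, secured by the butenyl substituent on C4 and by the more substituted allyl radical that C7 attack produces, and chemoselectivity for the conjugated diene over the isolated vinyl group, secured by the much faster addition of electrophilic radicals to 1,3-dienes and by keeping the oxidant near two equivalents. Buffered acetic acid at 25 °C should leave the dioxolane intact and prevent aromatisation.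

**Step 4**
Reactants: 6 tricyclic lactone acid
Product: 7 tricyclic lactone (6 with H in place of CO2H; C11 methyl on the concave face of the lactone, cis to C8 and C5, 11S)
Conditions: xylenes, 130 °C, argon
Reagents that add atoms: none
Why: Thermal decarboxylation of the malonic-type acid gives the lactone enol, which should ketonise by proton delivery to the exposed convex face of the cis-fused bicycle, so that the C11 methyl ends on the concave face (11S).

**Step 5**
Reactants: 7 tricyclic lactone
Product: 8 cis-diol lactone (7 without the isopropylidene group; free hydroxyls on C8 and C15)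
Conditions: AcOH/H2O (4:1), 45 °C
Reagents that add atoms: none
Why: Mild aqueous acid hydrolysis of the isopropylidene acetal frees the cis-diol while the lactone, the allylic C6–O bond and both olefins are left alone.

**Step 6**
Reactants: 8 cis-diol lactone
Product: 9 (2Z)-2-(but-3-en-1-yl)-3-[(2R,3R,4S)-3-formyl-4-methyl-5-oxooxolan-2-yl]prop-2-enal
Conditions: NaIO4 (1.2 equiv), THF/aqueous pH 7 phosphate buffer, 0 °C
Reagents that add atoms: none
Why: Periodate glycol cleavage (Malaprade reaction) opens the temporary carbocycle to the C8 aldehyde and the C15 enal, whose CHO is cis to C6 because both were ring members, and the neutral buffer avoids epimerisation at C7 and β-elimination of the lactone oxygen.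

**Step 7**
Reactants: 9 (2Z)-2-(but-3-en-1-yl)-3-[(2R,3R,4S)-3-formyl-4-methyl-5-oxooxolan-2-yl]prop-2-enal; 10 2-methylallylboronic acid pinacol ester
Product: 12 (2Z)-2-(but-3-en-1-yl)-3-{(2R,3S,4S)-3-[(1S)-1-hydroxy-3-methylbut-3-en-1-yl]-4-methyl-5-oxooxolan-2-yl}prop-2-enal, via O-pinacolboronate ester 11 (not isolated)
Conditions: 10 (1.05 equiv), (S)-3,3'-bis(2,4,6-triisopropylphenyl)-1,1'-binaphthyl-2,2'-diyl hydrogen phosphate (5 mol %), 4 Å molecular sieves, toluene, −40 °C; then pH 7 buffer
Reagents that add atoms: 2-methylallylboronic acid pinacol ester (10), CC(=C)CB1OC(C)(C)C(C)(C)O1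
Why: Chiral phosphoric acid-catalysed allylboration through a closed chair transition state, in which the saturated C8 aldehyde is more electrophilic than the α-substituted enal and the (S)-configured catalyst is expected to deliver the methallyl group to the Si face (the enantiomeric catalyst being the one that favours Re-face attack), which sets 8S and forms C8–C9; the O-boronate is hydrolysed on work-up.

**Step 8**
Reactants: 12 (2Z)-2-(but-3-en-1-yl)-3-{(2R,3S,4S)-3-[(1S)-1-hydroxy-3-methylbut-3-en-1-yl]-4-methyl-5-oxooxolan-2-yl}prop-2-enal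
Product: 13 (3S,4S,5R)-5-[(1Z)-2-(hydroxymethyl)hexa-1,5-dien-1-yl]-4-[(1S)-1-hydroxy-3-methylbut-3-en-1-yl]-3-methyloxolan-2-one
Conditions: NaBH4, CeCl3·7H2O, MeOH, −40 °C
Reagents that add atoms: none
Why: Luche reduction, in which the cerium-activated borohydride reduces the conjugated aldehyde by 1,2-addition at low temperature without touching the lactone or the olefin geometry.

**Step 9**
Reactants: 13 (3S,4S,5R)-5-[(1Z)-2-(hydroxymethyl)hexa-1,5-dien-1-yl]-4-[(1S)-1-hydroxy-3-methylbut-3-en-1-yl]-3-methyloxolan-2-one
Product: 14 (3S,4S,5R)-5-[(1Z)-2-{[tert-butyl(dimethyl)silyl]oxymethyl}hexa-1,5-dien-1-yl]-4-[(1S)-1-hydroxy-3-methylbut-3-en-1-yl]-3-methyloxolan-2-one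
Conditions: tert-butyldimethylsilyl chloride (1.05 equiv), imidazole, CH2Cl2, 0 °C
Reagents that add atoms: tert-butyldimethylsilyl chloride, CC(C)(C)[Si](C)(C)Cl
Why: Silylation is selective for the primary allylic C15 hydroxyl over the hindered secondary C8 carbinol.

**Step 10**
Reactants: 15 (tert-butyldimethylsilyloxy)acetaldehyde; 16 ethyl 2-(triphenylphosphoranylidene)propanoate
Product: 17 ethyl (2E)-4-[tert-butyl(dimethyl)silyl]oxy-2-methylbut-2-enoate
Conditions: CH2Cl2, 25 °C
Reagents that add atoms: ethyl 2-(triphenylphosphoranylidene)propanoate (16), CCOC(=O)C(C)=P(c1ccccc1)(c1ccccc1)c1ccccc1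
Why: Wittig olefination with the stabilised α-methyl ylide should give the trisubstituted (E)-enoate of the side chain.

**Step 11**
Reactants: 17 ethyl (2E)-4-[tert-butyl(dimethyl)silyl]oxy-2-methylbut-2-enoate
Product: 18 (2E)-4-[tert-butyl(dimethyl)silyl]oxy-2-methylbut-2-enoic acid
Conditions: LiOH·H2O, THF/MeOH/H2O, 25 °C; then 1 M HCl to pH 4, 0 °C
Reagents that add atoms: lithium hydroxide, [Li+].[OH-]
Why: Saponification of the ethyl ester, which the primary silyl ether survives, as it does the brief cold acidification.

**Step 12**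
Reactants: 14 (3S,4S,5R)-5-[(1Z)-2-{[tert-butyl(dimethyl)silyl]oxymethyl}hexa-1,5-dien-1-yl]-4-[(1S)-1-hydroxy-3-methylbut-3-en-1-yl]-3-methyloxolan-2-one; 18 (2E)-4-[tert-butyl(dimethyl)silyl]oxy-2-methylbut-2-enoic acid
Product: 20 acyclic C8 ester (14 acylated on the C8 oxygen by the (2E)-4-silyloxy-2-methylbut-2-enoyl group), via Yamaguchi mixed anhydride 19 (not isolated)
Conditions: 18, 2,4,6-trichlorobenzoyl chloride, Et3N, toluene, 25 °C; then 14, 4-(dimethylamino)pyridine, toluene, 25 °C
Reagents that add atoms: 2,4,6-trichlorobenzoyl chloride, O=C(Cl)c1c(Cl)cc(Cl)cc1Cl (its acyl group stays only in intermediate 19)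
Why: Yamaguchi esterification, in which 4-(dimethylamino)pyridine attacks the less hindered enoyl carbonyl of the mixed anhydride and the acylpyridinium acylates the hindered C8 carbinol with retention at C8 and without E/Z leakage of the tiglate-type olefin.

**Step 13**
Reactants: 20 acyclic C8 ester
Product: 21 bis-silyl ether of the target (ten-membered ring closed, C1=C10 ring-cis)
Conditions: second-generation Grubbs catalyst RuCl2(=CHPh)(PCy3)(H2IMes) (10 mol %), 1,4-benzoquinone (10 mol %), toluene (1 mM), 80 °C, argon sparge
Reagents that add atoms: none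
Why: Ring-closing metathesis between the monosubstituted C1 vinyl group and the 1,1-disubstituted C10 methallyl olefin, the only two reactive olefins (C4=C5 and the enoate are trisubstituted and inert), is driven by loss of ethylene, and in a ten-membered ring the ring-cis trisubstituted olefin is the less strained isomer, while the cis-lactone and the C4=C5 olefin pre-fold the chain.

**Step 14**
Reactants: 21 bis-silyl ether of the target
Product: 22 (3S,3aS,4S,6Z,10Z,11aR)-10-(hydroxymethyl)-3,6-dimethyl-2-oxo-2,3,3a,4,5,8,9,11a-octahydrocyclodeca[b]furan-4-yl (2E)-4-hydroxy-2-methylbut-2-enoate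
Conditions: HF·pyridine, pyridine, THF, 0 to 25 °C
Reagents that add atoms: none
Why: Fluoride cleaves both primary silyl ethers under buffered, non-basic conditions that should not cause acyl migration, lactone opening or epimerisation at C11.

**Compound list**
1 | (1S,2S)-3-bromocyclohexa-3,5-diene-1,2-diol | O[C@@H]1[C@H](O)C(Br)=CC=C1 | starting material
2 | (3aS,7aS)-4-bromo-2,2-dimethyl-3a,7a-dihydro-1,3-benzodioxole | CC1(C)O[C@H]2C=CC=C(Br)[C@H]2O1 | intermediate
3 | but-3-en-1-ylzinc bromide | C=CCC[Zn]Br | starting material
4 | (3aR,7aS)-4-(but-3-en-1-yl)-2,2-dimethyl-3a,7a-dihydro-1,3-benzodioxole | CC1(C)O[C@H]2C=CC=C(CCC=C)[C@H]2O1 | intermediate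
5 | methylmalonic acid | CC(C(=O)O)C(=O)O | starting material
6 | tricyclic lactone acid (11-carboxy-11-methyl γ-lactone cis-fused on C6/C7, anti to the dioxolane on C8/C15) | C=CCCC1=C[C@H]2OC(=O)[C@@](C(=O)O)(C)[C@H]2[C@@H]3OC(C)(C)O[C@H]13 | intermediate
7 | tricyclic lactone (11S methyl on the concave face) | C=CCCC1=C[C@H]2OC(=O)[C@@H](C)[C@H]2[C@@H]3OC(C)(C)O[C@H]13 | intermediate
8 | cis-diol lactone | C=CCCC1=C[C@H]2OC(=O)[C@@H](C)[C@H]2[C@H](O)[C@@H]1O | intermediate
9 | (2Z)-2-(but-3-en-1-yl)-3-[(2R,3R,4S)-3-formyl-4-methyl-5-oxooxolan-2-yl]prop-2-enal | C=CCC/C(C=O)=C/[C@H]1OC(=O)[C@@H](C)[C@H]1C=O | intermediate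
10 | 2-methylallylboronic acid pinacol ester | CC(=C)CB1OC(C)(C)C(C)(C)O1 | starting material
11 | O-pinacolboronate ester of 12 | C=CCC/C(C=O)=C/[C@H]1OC(=O)[C@@H](C)[C@H]1[C@H](CC(C)=C)OB2OC(C)(C)C(C)(C)O2 | intermediate
12 | (2Z)-2-(but-3-en-1-yl)-3-{(2R,3S,4S)-3-[(1S)-1-hydroxy-3-methylbut-3-en-1-yl]-4-methyl-5-oxooxolan-2-yl}prop-2-enal | C=CCC/C(C=O)=C/[C@H]1OC(=O)[C@@H](C)[C@H]1[C@@H](O)CC(C)=C | intermediate
13 | (3S,4S,5R)-5-[(1Z)-2-(hydroxymethyl)hexa-1,5-dien-1-yl]-4-[(1S)-1-hydroxy-3-methylbut-3-en-1-yl]-3-methyloxolan-2-one | C=CCC/C(CO)=C/[C@H]1OC(=O)[C@@H](C)[C@H]1[C@@H](O)CC(C)=C | intermediate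
14 | (3S,4S,5R)-5-[(1Z)-2-{[tert-butyl(dimethyl)silyl]oxymethyl}hexa-1,5-dien-1-yl]-4-[(1S)-1-hydroxy-3-methylbut-3-en-1-yl]-3-methyloxolan-2-one | C=CCC/C(CO[Si](C)(C)C(C)(C)C)=C/[C@H]1OC(=O)[C@@H](C)[C@H]1[C@@H](O)CC(C)=C | intermediate
15 | (tert-butyldimethylsilyloxy)acetaldehyde | O=CCO[Si](C)(C)C(C)(C)C | starting material
16 | ethyl 2-(triphenylphosphoranylidene)propanoate | CCOC(=O)C(C)=P(c1ccccc1)(c1ccccc1)c1ccccc1 | starting material
17 | ethyl (2E)-4-[tert-butyl(dimethyl)silyl]oxy-2-methylbut-2-enoate | CCOC(=O)/C(C)=C/CO[Si](C)(C)C(C)(C)C | intermediate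
18 | (2E)-4-[tert-butyl(dimethyl)silyl]oxy-2-methylbut-2-enoic acid | OC(=O)/C(C)=C/CO[Si](C)(C)C(C)(C)C | intermediate
19 | mixed anhydride of 18 with 2,4,6-trichlorobenzoic acid | O=C(OC(=O)/C(C)=C/CO[Si](C)(C)C(C)(C)C)c1c(Cl)cc(Cl)cc1Cl | intermediate
20 | acyclic C8 ester (metathesis precursor) | C=CCC/C(CO[Si](C)(C)C(C)(C)C)=C/[C@H]1OC(=O)[C@@H](C)[C@H]1[C@@H](OC(=O)/C(C)=C/CO[Si](C)(C)C(C)(C)C)CC(C)=C | intermediate
21 | bis-silyl ether of the target | C/C1=C/CC/C(CO[Si](C)(C)C(C)(C)C)=C/[C@H]2OC(=O)[C@@H](C)[C@H]2[C@@H](OC(=O)/C(C)=C/CO[Si](C)(C)C(C)(C)C)C1 | intermediate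
22 | (3S,3aS,4S,6Z,10Z,11aR)-10-(hydroxymethyl)-3,6-dimethyl-2-oxo-2,3,3a,4,5,8,9,11a-octahydrocyclodeca[b]furan-4-yl (2E)-4-hydroxy-2-methylbut-2-enoate | C/C1=C/CC/C(CO)=C/[C@H]2OC(=O)[C@@H](C)[C@H]2[C@@H](OC(=O)/C(C)=C/CO)C1 | target

**Step count and risks**
Total step count: 14. Longest linear sequence: 12 steps (steps 1–9 and 12–14, from diol 1).

Three steps most likely to fail:

- **Step 3 (key step).** The electrophilic radical may also add to the terminal vinyl group of the side chain, and the acidic medium may strip the dioxolane and let the diene aromatise. Fallback: setting out from 2, the same Mn(OAc)3/methylmalonic acid annulation is run on the bromodiene, which has no second olefin, to give bromo lactone acid F1. Decarboxylation as in step 4 gives bromo lactone F2, and Negishi coupling of its vinyl bromide with 3 (PdCl2(dppf), THF) returns to the route at 7.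

- **Step 7.** Allylation may occur at both aldehydes or at the conjugated one, facial selectivity at C8 may erode if catalyst and substrate are mismatched, and the aldehyde-bearing C7 may epimerise. Fallback: setting out from 9, the conjugated aldehyde alone is reduced under Luche conditions in aqueous ethanol at −15 °C, where the saturated aldehyde is masked as its hydrate, to give hydroxy aldehyde F3. Silylation (tert-butyldimethylsilyl chloride, imidazole, 0 °C) gives silyloxy aldehyde F4. Methallylboration of its single aldehyde with 10 under the same catalyst then gives, through boronate ester F5, alcohol 14, where the route is rejoined.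

- **Step 13.** Intermolecular metathesis (oligomerisation) may outrun closure of the strained ten-membered ring, or the ring may close to the ring-trans olefin. Fallback: setting out from 14, the ring-closing metathesis is moved in front of the acylation and run on the free C8 carbinol, where no bulky acyl group crowds the methallyl olefin, to give macrocyclic alcohol F6. Yamaguchi acylation of F6 with mixed anhydride 19 returns to the route at 21.

**Further compounds**
F1 | step 3 | bromo lactone acid (6 with Br on C4 in place of the butenyl chain) | BrC1=C[C@H]2OC(=O)[C@@](C(=O)O)(C)[C@H]2[C@@H]3OC(C)(C)O[C@H]13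
F2 | step 3 | bromo lactone (7 with Br on C4 in place of the butenyl chain) | BrC1=C[C@H]2OC(=O)[C@@H](C)[C@H]2[C@@H]3OC(C)(C)O[C@H]13
F3 | step 7 | hydroxy aldehyde (9 with the C15 aldehyde reduced to CH2OH) | C=CCC/C(CO)=C/[C@H]1OC(=O)[C@@H](C)[C@H]1C=O
F4 | step 7 | silyloxy aldehyde (tert-butyldimethylsilyl ether of F3) | C=CCC/C(CO[Si](C)(C)C(C)(C)C)=C/[C@H]1OC(=O)[C@@H](C)[C@H]1C=O
F5 | step 7 | boronate ester (O-pinacolboronate of 14) | C=CCC/C(CO[Si](C)(C)C(C)(C)C)=C/[C@H]1OC(=O)[C@@H](C)[C@H]1[C@H](CC(C)=C)OB2OC(C)(C)C(C)(C)O2
F6 | step 13 | macrocyclic alcohol (21 with free C8 hydroxyl) | C/C1=C/CC/C(CO[Si](C)(C)C(C)(C)C)=C/[C@H]2OC(=O)[C@@H](C)[C@H]2[C@@H](O)C1
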